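(All runs are calculated for an exercise; scatter was added.)

**One constant.** I read a single constant from north, not one for each step, and carry it to these flasks.

| flask | G | E | remark | time |
|---|---|---|---|---|
| north | 13 mM | 4 equiv | run made earlier |  |
| blue | 20 mM | 4.00 equiv |  | 40 min |
| grey | 20 mM | 1.50 equiv |  | 40 min |
| red | 20 mM | 1.20 equiv |  | 40 min |

- north (time / min: D / %): 2.00: 1.2; 4.00: 5.2; 10.0: 20.0; 25.0: 43.6

(each reading ± 0.5 percentage points)

- the analysis behind the earlier runs scatters by 0.5 percentage points, standard deviation

1. which of these holds the largest part of the G at the end of blue (G / X / D)
2. which of these holds the largest part of the G at the end of grey (G / X / D)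
3. which of these holds the largest part of the G at the end of red (G / X / D)
4. amount of D at the end of blue, in percent of the G charged

**Clearing constant.** Between 10.0 min and 25.0 min in north, the part of G not yet D falls from 80.0% to 56.4%. That gives 0.0233 min⁻¹, the clearing constant: the pseudo-first-order rate of that fall at north's charge of E. Blue holds 1.54 times north's E, so each blue minute counts as 1.54 north minutes, and blue runs 36.5 min of them past north's last reading.

**Bracket.** Running the constant unchanged through that stretch, with E held at its charge, gives an upper mark of 75.9% D, which is an estimate and not a proven limit. The loose floor is north's 43.6%. Two E per D take at most two of the 4.00 equiv, so if nothing else uses E it stays above half its charge. Counting the stretch at half speed gives an estimated lower mark of 63.2%. Grey and red reach 23.1 min and 18.5 min in north minutes, fewer than north's 25.0 min, so I hold D below 43.6% there. That leaves G and X together above 56.4% in grey and red, and north's lag, read as 1.89 min, is short beside its 25.0 min, so I expect X to be the smaller of the two and G to lead in both.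

**Result.** The forecast says D, X, X and 80% D (72% to 87%), with “X should lead” in grey and red, and its central value stands above my upper mark. Blue ends with 63.3% D, level with my lower mark, while G leads in grey at 53.2% and in red at 60.4%.

    G + E → X (k = 0.0150 M⁻¹ s⁻¹)
    E + X → D (k = 0.0710 M⁻¹ s⁻¹)
    D → L (k = 1.50 × 10⁻⁴ s⁻¹)
    E → Z (k = 1.10 × 10⁻⁴ s⁻¹)

**Second flask.** The same flask as blue read at 25 min gets the bracket 51.8% to 58.8%, and it gives 57.7%, near the upper mark. In blue, X passes to D with a half-life of 4.8 min at the end, shorter than the 77 min with which D passes to L, and D holds the largest part at 63.3%. That 77 min is longer than blue's 40 min, yet L stands at 16.0% by the end of blue.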